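## Retrosynthetic overview

1. Target 40 is traced back to cyclodeca-3,7-dienone 24: C15 ester and protecting-group release last, C13 by Eschenmoser methylenation, the lactone by oxidation of a 1,4-diol, C8–OH by oxazaborolidine reduction.
2. Feature used: in the ten-membered ring C1–C10 the oxygen-bearing C8 is 1,3 to C5 through C4. Reconnecting C4–C8 gives cyclopentane ring A (C4–C5–C6–C7–C8) fused to cycloheptene ring B (C8–C9–C10=C1–C2–C3–C4), in which C1=C10 can only be ring-cis. Hence 24 comes from hydroxy mesylate 22 by C4–C8 fragmentation.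
3. 22 is assembled on ring A: ring B by ring-closing metathesis, C8–C9 by allylzinc addition, C7–C11 by enolate alkylation, C4/C5 by desymmetrising reduction of dione 7, itself made from γ-keto ester 4.
4. Ring order: ring A (step 2), ring B (step 12), ten-membered ring by cutting the A/B bond (step 14), lactone ring (step 17).

Key step: step 14

Remark on numbering: germacrane locants are used throughout (ring C1–C10; C14 on C10, C15 on C4, lactone oxygen on C8, C11–C12(–C13) on C7). "Ring-cis" and "ring-trans" describe how the ring passes through a double bond; by CIP rules C1=C10 is E and C4=C5 is Z in these compounds, because the oxygenated C14 and C15 outrank the ring carbons.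

## Route

Step 1
Reactants: 1 5-bromopent-1-ene; 2 methyl 4-chloro-4-oxobutanoate
Product: 4 methyl 4-oxonon-8-enoate, via pent-4-en-1-ylmagnesium bromide 3 (not isolated)
Conditions: Mg, THF, rt; then 2, Fe(acac)3 (3 mol %), THF, −78 °C
Reagents that add atoms: none
Why: Iron-catalysed acylation of a Grignard reagent by an acid chloride (cross-coupling-type ketone synthesis) is much faster at −78 °C than addition to the methyl ester or to the ketone formed, so the γ-keto ester should result with the terminal alkene untouched.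

Step 2
Reactants: 4 methyl 4-oxonon-8-enoate
Product: 5 2-(but-3-en-1-yl)cyclopentane-1,3-dione
Conditions: KOtBu (2.2 equiv), THF, reflux; then aq. HCl
Reagents that add atoms: none
Why: Intramolecular Claisen (Dieckmann-type) condensation, in which only the C5 enolate can reach the ester through a five-membered transition state and deprotonation of the acidic 1,3-dione pulls the equilibrium over; this closes ring A.

Step 3
Reactants: 5 2-(but-3-en-1-yl)cyclopentane-1,3-dione
Product: 6 2-(but-3-en-1-yl)-2-(hydroxymethyl)cyclopentane-1,3-dione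
Conditions: aq. CH2O (37%), Et3N (cat.), THF, 0 °C → rt
Reagents that add atoms: formaldehyde C=O
Why: Aldol hydroxymethylation of the enolised 2-alkyl-1,3-dione by formaldehyde at its single nucleophilic carbon installs C15 and makes C4 quaternary (not yet stereogenic, the two carbonyls being equivalent).

Step 4
Reactants: 6 2-(but-3-en-1-yl)-2-(hydroxymethyl)cyclopentane-1,3-dione
Product: 7 2-(but-3-en-1-yl)-2-{[(tert-butyldiphenylsilyl)oxy]methyl}cyclopentane-1,3-dione
Conditions: t-BuPh2SiCl, imidazole, DMF, 0 °C → rt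
Reagents that add atoms: tert-butyl(chloro)diphenylsilane CC(C)(C)[Si](Cl)(c1ccccc1)c1ccccc1
Why: Silylation of the primary alcohol under neutral imidazole conditions removes the free β-hydroxyl that could undergo retro-aldol loss of formaldehyde and installs the bulky group used for face discrimination in step 5.

Step 5
Reactants: 7 2-(but-3-en-1-yl)-2-{[(tert-butyldiphenylsilyl)oxy]methyl}cyclopentane-1,3-dione
Product: 8 (2S,3S)-2-(but-3-en-1-yl)-2-{[(tert-butyldiphenylsilyl)oxy]methyl}-3-hydroxycyclopentan-1-one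
Conditions: (R)-1-methyl-3,3-diphenyltetrahydro-1H,3H-pyrrolo[1,2-c][1,3,2]oxazaborole [(R)-Me-CBS, 20 mol %], catecholborane (1.1 equiv), toluene, −78 °C; then MeOH, pH 7 buffer
Reagents that add atoms: none
Why: Corey–Bakshi–Shibata reduction used as a desymmetrisation: the (R)-catalyst makes whichever carbonyl reacts an S carbinol (quaternary C4 as the large flank, CH2 as the small one), and because the catalyst–borane complex should approach anti to the bulky CH2OSi(t-Bu)Ph2 group, the carbonyl whose catalyst-preferred face lies on the butenyl side is reduced, placing OH cis to C15 and fixing C4 as S.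

Step 6
Reactants: 8 (2S,3S)-2-(but-3-en-1-yl)-2-{[(tert-butyldiphenylsilyl)oxy]methyl}-3-hydroxycyclopentan-1-one
Product: 9 (1S,2S)-2-(but-3-en-1-yl)-2-{[(tert-butyldiphenylsilyl)oxy]methyl}-3-oxocyclopentyl pivalate
Conditions: t-BuCOCl, pyridine, 4-(dimethylamino)pyridine (cat.), CH2Cl2, 0 °C → rt
Reagents that add atoms: pivaloyl chloride CC(C)(C)C(=O)Cl
Why: Nucleophile-catalysed acylation protects the hindered secondary alcohol as a pivalate, which has no α-hydrogen, blocks retro-aldol opening under the strong base of step 7 and is cleaved without a separate operation in step 10.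

Step 7
Reactants: 9 (1S,2S)-2-(but-3-en-1-yl)-2-{[(tert-butyldiphenylsilyl)oxy]methyl}-3-oxocyclopentyl pivalate; 10 tert-butyl bromoacetate
Product: 12 tert-butyl 2-[(1R,3S,4S)-3-(but-3-en-1-yl)-3-{[(tert-butyldiphenylsilyl)oxy]methyl}-2-oxo-4-(pivaloyloxy)cyclopentyl]acetate, via lithium enolate 11 (not isolated)
Conditions: LiN(iPr)2, THF, −78 °C; then 10, DMPU, −78 → −40 °C
Reagents that add atoms: none
Why: Kinetic enolate alkylation: C7 is the only enolisable position (C4 is quaternary), and the bromoacetate should enter anti to the C5 pivaloyloxy and C15 silyloxymethyl groups that share one face of the enolate, setting C7 as R (acetate arm trans to the C5 oxygen).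

Step 8
Reactants: 13 3-chloro-2-(chloromethyl)prop-1-ene; 14 (4-methoxyphenyl)methanol
Product: 16 1-({[2-(chloromethyl)prop-2-en-1-yl]oxy}methyl)-4-methoxybenzene, via sodium 4-methoxybenzyl oxide 15 (not isolated)
Conditions: NaH, THF, 0 °C; then 13 (3 equiv), Bu4NI (cat.), THF/DMF, rt
Reagents that add atoms: none
Why: Williamson ether synthesis; the threefold excess of the symmetrical dichloride keeps substitution at the mono stage.

Step 9
Reactants: 12 tert-butyl 2-[(1R,3S,4S)-3-(but-3-en-1-yl)-3-{[(tert-butyldiphenylsilyl)oxy]methyl}-2-oxo-4-(pivaloyloxy)cyclopentyl]acetate; 16 1-({[2-(chloromethyl)prop-2-en-1-yl]oxy}methyl)-4-methoxybenzene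
Product: 18 tert-butyl 2-[(1R,2S,3S,4S)-3-(but-3-en-1-yl)-3-{[(tert-butyldiphenylsilyl)oxy]methyl}-2-hydroxy-2-{2-[(4-methoxybenzyloxy)methyl]prop-2-en-1-yl}-4-(pivaloyloxy)cyclopentyl]acetate, via allylzinc chloride 17 (not isolated)
Conditions: Zn dust, LiCl, THF, rt; then 12, THF, −78 → 0 °C; aq. NH4Cl
Reagents that add atoms: none
Why: Zinc insertion into the allylic chloride gives an allylzinc reagent that adds to the hindered ketone through a closed six-membered transition state (Barbier-type allylation) faster than it attacks either ester, and attack anti to the C7 arm should give the 8S tertiary alcohol with OH trans to C15 (C8 is not a stereocentre of ketone 24, so this centre only defines the ring fusion of the precursor).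

Step 10
Reactants: 18 tert-butyl 2-[(1R,2S,3S,4S)-3-(but-3-en-1-yl)-3-{[(tert-butyldiphenylsilyl)oxy]methyl}-2-hydroxy-2-{2-[(4-methoxybenzyloxy)methyl]prop-2-en-1-yl}-4-(pivaloyloxy)cyclopentyl]acetate
Product: 19 (1S,2S,3S,5S)-2-(but-3-en-1-yl)-2-{[(tert-butyldiphenylsilyl)oxy]methyl}-5-(2-hydroxyethyl)-1-{2-[(4-methoxybenzyloxy)methyl]prop-2-en-1-yl}cyclopentane-1,3-diol
Conditions: LiAlH4, THF, 0 °C → rt; then H2O, aq. NaOH, H2O
Reagents that add atoms: none
Why: Hydride reduction converts the tert-butyl ester into the C12 primary alcohol and cleaves the pivalate in the same operation, while the silyl and 4-methoxybenzyl ethers and the alkenes are inert.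

Step 11
Reactants: 19 (1S,2S,3S,5S)-2-(but-3-en-1-yl)-2-{[(tert-butyldiphenylsilyl)oxy]methyl}-5-(2-hydroxyethyl)-1-{2-[(4-methoxybenzyloxy)methyl]prop-2-en-1-yl}cyclopentane-1,3-diol
Product: 20 (1S,2S,3S,5S)-2-(but-3-en-1-yl)-5-{2-[(tert-butyldimethylsilyl)oxy]ethyl}-2-{[(tert-butyldiphenylsilyl)oxy]methyl}-1-{2-[(4-methoxybenzyloxy)methyl]prop-2-en-1-yl}cyclopentane-1,3-diol
Conditions: t-BuMe2SiCl (1.05 equiv), imidazole, CH2Cl2, 0 °C
Reagents that add atoms: tert-butyl(chloro)dimethylsilane CC(C)(C)[Si](C)(C)Cl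
Why: Steric discrimination in silylation: the primary C12 hydroxyl reacts far faster than the neopentyl-type secondary C5–OH or the tertiary C8–OH.

Step 12
Reactants: 20 (1S,2S,3S,5S)-2-(but-3-en-1-yl)-5-{2-[(tert-butyldimethylsilyl)oxy]ethyl}-2-{[(tert-butyldiphenylsilyl)oxy]methyl}-1-{2-[(4-methoxybenzyloxy)methyl]prop-2-en-1-yl}cyclopentane-1,3-diol
Product: 21 trans-fused hydroazulene diol (1S,7S,8S,10S)-10-{2-[(tert-butyldimethylsilyl)oxy]ethyl}-7-{[(tert-butyldiphenylsilyl)oxy]methyl}-3-{[(4-methoxybenzyl)oxy]methyl}bicyclo[5.3.0]dec-3-ene-1,8-diol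
Conditions: second-generation Grubbs catalyst (5 mol %), CH2Cl2 (0.005 M), 40 °C
Reagents that add atoms: none
Why: Ring-closing metathesis between the monosubstituted and the 1,1-disubstituted alkene closes seven-membered ring B with loss of ethene; the ring size allows only the ring-cis trisubstituted C1=C10 bond, and the trans disposition of the two chains on ring A gives the trans-fused bicycle.

Step 13
Reactants: 21 trans-fused hydroazulene diol
Product: 22 (1S,7S,8S,10S)-10-{2-[(tert-butyldimethylsilyl)oxy]ethyl}-7-{[(tert-butyldiphenylsilyl)oxy]methyl}-1-hydroxy-3-{[(4-methoxybenzyl)oxy]methyl}bicyclo[5.3.0]dec-3-en-8-yl methanesulfonate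
Conditions: MeSO2Cl, Et3N, CH2Cl2, −20 → 0 °C
Reagents that add atoms: methanesulfonyl chloride CS(=O)(=O)Cl
Why: Sulfonylation through sulfene is selective for the secondary C5–OH over the tertiary C8–OH and retains configuration at C5, so the mesylate stays cis to C15; the product is used at once.

Step 14
Reactants: 22 hydroxy mesylate (C5–OMs cis to C15, C8–OH trans to C15)
Product: 24 (3E,7Z,10R)-10-{2-[(tert-butyldimethylsilyl)oxy]ethyl}-7-{[(tert-butyldiphenylsilyl)oxy]methyl}-3-{[(4-methoxybenzyl)oxy]methyl}cyclodeca-3,7-dien-1-one, via potassium alkoxide 23 (not isolated)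
Conditions: KN(SiMe3)2 (1.0 equiv), THF, −78 → −20 °C; then pH 7 buffer
Reagents that add atoms: none
Why: KN(SiMe3)2 removes the proton of the tertiary C8–OH, and in alkoxide 23 the oxygen lone pair forms the C8=O π bond while the C4–C8 σ bond becomes the C4=C5 π bond and mesylate leaves C5, all in one concerted heterolytic step. This is a Wharton-type Grob fragmentation of a cyclic 1,3-diol monosulfonate, the reaction type long used to open decalins to cyclodecenones. No ring is closed by bond formation: the ten-membered ring appears when the bond shared by ring A and ring B is cut, so the unfavourable end-to-end closure of a medium ring is avoided. No stereocentre is created and C7 is carried through; the new stereo-element, the ring-trans C4=C5 bond, follows stereospecifically from the anti elimination because the mesylate is cis to C15 on ring A, while the ring-cis C1=C10 bond was fixed beforehand in ring B. The step needs fragmentation to outrun E2 loss of the mesylate, epimerisation at C7 and drift of C1=C10 into conjugation: in the trans-fused bicycle the mesylate is pseudo-equatorial and close to antiperiplanar to C4–C8 (estimated 155–160°), exactly one equivalent of base is used cold, and the only by-product, potassium mesylate, is not basic.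

Step 15
Reactants: 24 cyclodeca-3,7-dien-1-one
Product: 25 (1S,3E,7Z,10R)-10-{2-[(tert-butyldimethylsilyl)oxy]ethyl}-7-{[(tert-butyldiphenylsilyl)oxy]methyl}-3-{[(4-methoxybenzyl)oxy]methyl}cyclodeca-3,7-dien-1-ol
Conditions: (R)-Me-CBS (50 mol %), catecholborane, toluene, −78 → −40 °C; then MeOH, pH 7 buffer
Reagents that add atoms: none
Why: Corey–Bakshi–Shibata reduction under catalyst control: with catecholborane (which leaves the alkenes alone) the (R)-catalyst treats branched C7 as the large and C9H2 as the small flank and should deliver hydride to give the 8S alcohol, the configuration needed for the trans-fused lactone.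

Step 16
Reactants: 25 8S alcohol
Product: 26 (1S,3E,7Z,10R)-7-{[(tert-butyldiphenylsilyl)oxy]methyl}-10-(2-hydroxyethyl)-3-{[(4-methoxybenzyl)oxy]methyl}cyclodeca-3,7-dien-1-ol
Conditions: HF·pyridine, pyridine, THF, 0 °C
Reagents that add atoms: none
Why: Buffered HF·pyridine cleaves the primary tert-butyldimethylsilyl ether much faster than the tert-butyldiphenylsilyl ether, and the buffered medium avoids acid-induced transannular cyclisation of the 1,5-diene.

Step 17
Reactants: 26 1,4-diol
Product: 29 (7R,8S)-15-[(tert-butyldiphenylsilyl)oxy]-14-[(4-methoxybenzyl)oxy]-13-norgermacra-1(10),4-dien-12,8-olide, via hydroxy aldehyde 27 (not isolated), via lactol 28 (not isolated)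
Conditions: 2,2,6,6-tetramethylpiperidin-1-oxyl (20 mol %), PhI(OAc)2 (2.5 equiv), CH2Cl2, rt
Reagents that add atoms: none
Why: Oxoammonium (TEMPO) oxidation is selective for the primary alcohol; the aldehyde is trapped by the C8 hydroxyl as a lactol, which is oxidised on to the γ-lactone (oxidative lactonisation of a 1,4-diol), the trans ring fusion being fixed by C7 and C8.

Step 18
Reactants: 29 trans-fused γ-lactone
Product: 33 (7R,8S)-15-[(tert-butyldiphenylsilyl)oxy]-14-[(4-methoxybenzyl)oxy]germacra-1(10),4,11(13)-trien-12,8-olide, via lactone lithium enolate 30 (not isolated), via Mannich base 31 (not isolated), via methiodide 32 (not isolated)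
Conditions: LiN(iPr)2, THF, −78 °C; Me2N=CH2+ I−, −78 °C → rt; then MeI, MeOH, rt; then aq. NaHCO3, CH2Cl2, rt
Reagents that add atoms: N,N-dimethylmethyleneiminium iodide (Eschenmoser's salt) C=[N+](C)C.[I-]
Why: Eschenmoser methylenation: Mannich reaction of the lactone enolate with the iminium salt, N-methylation and Hofmann-type elimination give the exocyclic C11=C13 bond, and the C11 stereocentre of the intermediates disappears.

Step 19
Reactants: 33 α-methylene lactone
Product: 34 (7R,8S)-15-hydroxy-14-[(4-methoxybenzyl)oxy]germacra-1(10),4,11(13)-trien-12,8-olide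
Conditions: Bu4NF, AcOH (1:1), THF, 0 °C → rt
Reagents that add atoms: none
Why: Fluoride cleavage of the silyl ether, buffered with acetic acid so that the α-methylene lactone is not exposed to basic fluoride or alkoxide.

Step 20
Reactants: 35 2-hydroxy-2-methylpropanoic acid
Product: 37 2-methyl-2-[(triethylsilyl)oxy]propanoic acid, via bis-silyl derivative 36 (not isolated)
Conditions: Et3SiOTf (2.2 equiv), 2,6-lutidine, CH2Cl2, 0 °C; then THF/H2O, K2CO3 (cat.), rt; pH 4 work-up
Reagents that add atoms: triethylsilyl trifluoromethanesulfonate CC[Si](CC)(CC)OS(=O)(=O)C(F)(F)F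
Why: Exhaustive silylation followed by selective hydrolysis of the labile silyl ester leaves the tertiary silyl ether, giving an acid whose hydroxyl cannot self-acylate.

Step 21
Reactants: 34 C15 alcohol; 37 2-methyl-2-[(triethylsilyl)oxy]propanoic acid
Product: 38 (7R,8S)-14-[(4-methoxybenzyl)oxy]-15-({2-methyl-2-[(triethylsilyl)oxy]propanoyl}oxy)germacra-1(10),4,11(13)-trien-12,8-olide
Conditions: EDC·HCl, 4-(dimethylamino)pyridine, CH2Cl2, 0 °C → rt
Reagents that add atoms: none
Why: Carbodiimide/aminopyridine (Steglich) esterification acylates the primary allylic C15–OH under neutral conditions tolerated by the α-methylene lactone.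

Step 22
Reactants: 38 C15 ester
Product: 39 (7R,8S)-14-hydroxy-15-({2-methyl-2-[(triethylsilyl)oxy]propanoyl}oxy)germacra-1(10),4,11(13)-trien-12,8-olide
Conditions: DDQ (1.3 equiv), CH2Cl2/pH 7 buffer (10:1), 0 °C
Reagents that add atoms: none
Why: Oxidative cleavage of the 4-methoxybenzyl ether by DDQ (hydride abstraction, then hydrolysis of the oxocarbenium ion) in a buffered two-phase medium frees C14–OH without affecting the silyl ether, the esters or the alkenes.

Step 23
Reactants: 39 silyl-protected target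
Product: 40 CNP0194188.1, (7R,8S)-14-hydroxy-15-[(2-hydroxy-2-methylpropanoyl)oxy]germacra-1(10),4,11(13)-trien-12,8-olide
Conditions: HF·pyridine, pyridine, THF, 0 °C → rt
Reagents that add atoms: none
Why: Fluoride-mediated desilylation under buffered conditions removes the triethylsilyl group without ester migration, conjugate addition to the methylene lactone or transannular cyclisation, giving the target.

## Compound list

1 | 5-bromopent-1-ene | C=CCCCBr | starting material
2 | methyl 4-chloro-4-oxobutanoate | COC(=O)CCC(=O)Cl | starting material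
3 | pent-4-en-1-ylmagnesium bromide | C=CCCC[Mg]Br | intermediate (not isolated)
4 | methyl 4-oxonon-8-enoate | COC(=O)CCC(=O)CCCC=C | intermediate
5 | 2-(but-3-en-1-yl)cyclopentane-1,3-dione | C=CCCC1C(=O)CCC1=O | intermediate
6 | 2-(but-3-en-1-yl)-2-(hydroxymethyl)cyclopentane-1,3-dione | C=CCCC1(CO)C(=O)CCC1=O | intermediate
7 | 2-(but-3-en-1-yl)-2-{[(tert-butyldiphenylsilyl)oxy]methyl}cyclopentane-1,3-dione | C=CCCC1(CO[Si](c2ccccc2)(c2ccccc2)C(C)(C)C)C(=O)CCC1=O | intermediate
8 | (2S,3S)-2-(but-3-en-1-yl)-2-{[(tert-butyldiphenylsilyl)oxy]methyl}-3-hydroxycyclopentan-1-one (OH cis to CH2OSi; C4 S, C5 S) | O[C@H]1CCC(=O)[C@@]1(CCC=C)CO[Si](c2ccccc2)(c2ccccc2)C(C)(C)C | intermediate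
9 | (1S,2S)-2-(but-3-en-1-yl)-2-{[(tert-butyldiphenylsilyl)oxy]methyl}-3-oxocyclopentyl pivalate | CC(C)(C)C(=O)O[C@H]1CCC(=O)[C@@]1(CCC=C)CO[Si](c2ccccc2)(c2ccccc2)C(C)(C)C | intermediate
10 | tert-butyl bromoacetate | CC(C)(C)OC(=O)CBr | starting material
11 | lithium enolate of 9 (C7=C8–OLi) | CC(C)(C)C(=O)O[C@H]1CC=C(O[Li])[C@@]1(CCC=C)CO[Si](c2ccccc2)(c2ccccc2)C(C)(C)C | intermediate (not isolated)
12 | tert-butyl 2-[(1R,3S,4S)-3-(but-3-en-1-yl)-3-{[(tert-butyldiphenylsilyl)oxy]methyl}-2-oxo-4-(pivaloyloxy)cyclopentyl]acetate (C7 R; arm trans to C5–O) | CC(C)(C)C(=O)O[C@H]1C[C@H](CC(=O)OC(C)(C)C)C(=O)[C@@]1(CCC=C)CO[Si](c2ccccc2)(c2ccccc2)C(C)(C)C | intermediate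
13 | 3-chloro-2-(chloromethyl)prop-1-ene | C=C(CCl)CCl | starting material
14 | (4-methoxyphenyl)methanol | COc1ccc(CO)cc1 | starting material
15 | sodium 4-methoxybenzyl oxide | COc1ccc(CO[Na])cc1 | intermediate (not isolated)
16 | 1-({[2-(chloromethyl)prop-2-en-1-yl]oxy}methyl)-4-methoxybenzene | C=C(CCl)COCc1ccc(OC)cc1 | intermediate
17 | {2-[(4-methoxybenzyloxy)methyl]prop-2-en-1-yl}zinc chloride | C=C(C[Zn]Cl)COCc1ccc(OC)cc1 | intermediate (not isolated)
18 | tert-butyl 2-[(1R,2S,3S,4S)-3-(but-3-en-1-yl)-3-{[(tert-butyldiphenylsilyl)oxy]methyl}-2-hydroxy-2-{2-[(4-methoxybenzyloxy)methyl]prop-2-en-1-yl}-4-(pivaloyloxy)cyclopentyl]acetate (C8–OH trans to C15) | CC(C)(C)C(=O)O[C@H]1C[C@H](CC(=O)OC(C)(C)C)[C@@](O)(CC(=C)COCc2ccc(OC)cc2)[C@@]1(CCC=C)CO[Si](c3ccccc3)(c3ccccc3)C(C)(C)C | intermediate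
19 | (1S,2S,3S,5S)-2-(but-3-en-1-yl)-2-{[(tert-butyldiphenylsilyl)oxy]methyl}-5-(2-hydroxyethyl)-1-{2-[(4-methoxybenzyloxy)methyl]prop-2-en-1-yl}cyclopentane-1,3-diol | O[C@H]1C[C@H](CCO)[C@@](O)(CC(=C)COCc2ccc(OC)cc2)[C@@]1(CCC=C)CO[Si](c3ccccc3)(c3ccccc3)C(C)(C)C | intermediate
20 | (1S,2S,3S,5S)-2-(but-3-en-1-yl)-5-{2-[(tert-butyldimethylsilyl)oxy]ethyl}-2-{[(tert-butyldiphenylsilyl)oxy]methyl}-1-{2-[(4-methoxybenzyloxy)methyl]prop-2-en-1-yl}cyclopentane-1,3-diol | O[C@H]1C[C@H](CCO[Si](C)(C)C(C)(C)C)[C@@](O)(CC(=C)COCc2ccc(OC)cc2)[C@@]1(CCC=C)CO[Si](c3ccccc3)(c3ccccc3)C(C)(C)C | intermediate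
21 | trans-fused hydroazulene diol, (1S,7S,8S,10S)-10-{2-[(tert-butyldimethylsilyl)oxy]ethyl}-7-{[(tert-butyldiphenylsilyl)oxy]methyl}-3-{[(4-methoxybenzyl)oxy]methyl}bicyclo[5.3.0]dec-3-ene-1,8-diol (germacrane 4S,5S,7S,8S; C5–OH cis to C15) | O[C@H]1C[C@H](CCO[Si](C)(C)C(C)(C)C)[C@@]2(O)C/C(COCc3ccc(OC)cc3)=C\CC[C@]12CO[Si](c3ccccc3)(c3ccccc3)C(C)(C)C | intermediate
22 | hydroxy mesylate, (1S,7S,8S,10S)-10-{2-[(tert-butyldimethylsilyl)oxy]ethyl}-7-{[(tert-butyldiphenylsilyl)oxy]methyl}-1-hydroxy-3-{[(4-methoxybenzyl)oxy]methyl}bicyclo[5.3.0]dec-3-en-8-yl methanesulfonate | CS(=O)(=O)O[C@H]1C[C@H](CCO[Si](C)(C)C(C)(C)C)[C@@]2(O)C/C(COCc3ccc(OC)cc3)=C\CC[C@]12CO[Si](c3ccccc3)(c3ccccc3)C(C)(C)C | intermediate (key-step precursor)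
23 | potassium C8 alkoxide of 22 | CS(=O)(=O)O[C@H]1C[C@H](CCO[Si](C)(C)C(C)(C)C)[C@@]2(O[K])C/C(COCc3ccc(OC)cc3)=C\CC[C@]12CO[Si](c3ccccc3)(c3ccccc3)C(C)(C)C | intermediate (not isolated)
24 | (3E,7Z,10R)-10-{2-[(tert-butyldimethylsilyl)oxy]ethyl}-7-{[(tert-butyldiphenylsilyl)oxy]methyl}-3-{[(4-methoxybenzyl)oxy]methyl}cyclodeca-3,7-dien-1-one (C1=C10 ring-cis, C4=C5 ring-trans, C8 ketone, C7 R) | O=C1C/C(COCc2ccc(OC)cc2)=C\CC/C(CO[Si](c2ccccc2)(c2ccccc2)C(C)(C)C)=C/C[C@@H]1CCO[Si](C)(C)C(C)(C)C | intermediate (key-step product)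
25 | (1S,3E,7Z,10R)-10-{2-[(tert-butyldimethylsilyl)oxy]ethyl}-7-{[(tert-butyldiphenylsilyl)oxy]methyl}-3-{[(4-methoxybenzyl)oxy]methyl}cyclodeca-3,7-dien-1-ol (7R,8S) | O[C@H]1C/C(COCc2ccc(OC)cc2)=C\CC/C(CO[Si](c2ccccc2)(c2ccccc2)C(C)(C)C)=C/C[C@@H]1CCO[Si](C)(C)C(C)(C)C | intermediate
26 | (1S,3E,7Z,10R)-7-{[(tert-butyldiphenylsilyl)oxy]methyl}-10-(2-hydroxyethyl)-3-{[(4-methoxybenzyl)oxy]methyl}cyclodeca-3,7-dien-1-ol | O[C@H]1C/C(COCc2ccc(OC)cc2)=C\CC/C(CO[Si](c2ccccc2)(c2ccccc2)C(C)(C)C)=C/C[C@@H]1CCO | intermediate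
27 | hydroxy aldehyde (C12 aldehyde, C8–OH; 7R,8S) | O[C@H]1C/C(COCc2ccc(OC)cc2)=C\CC/C(CO[Si](c2ccccc2)(c2ccccc2)C(C)(C)C)=C/C[C@@H]1CC=O | intermediate (not isolated)
28 | lactol (C12 hemiacetal, both anomers; 7R,8S) | C1C(O)O[C@H]2C/C(COCc3ccc(OC)cc3)=C\CC/C(CO[Si](c3ccccc3)(c3ccccc3)C(C)(C)C)=C/C[C@H]12 | intermediate (not isolated)
29 | (7R,8S)-15-[(tert-butyldiphenylsilyl)oxy]-14-[(4-methoxybenzyl)oxy]-13-norgermacra-1(10),4-dien-12,8-olide (trans-fused γ-lactone) | C1C(=O)O[C@H]2C/C(COCc3ccc(OC)cc3)=C\CC/C(CO[Si](c3ccccc3)(c3ccccc3)C(C)(C)C)=C/C[C@H]12 | intermediate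
30 | lithium enolate of lactone 29 | C1=C(O[Li])O[C@H]2C/C(COCc3ccc(OC)cc3)=C\CC/C(CO[Si](c3ccccc3)(c3ccccc3)C(C)(C)C)=C/C[C@H]12 | intermediate (not isolated)
31 | Mannich base, 11-[(dimethylamino)methyl] lactone (C11 epimers) | CN(C)CC1C(=O)O[C@H]2C/C(COCc3ccc(OC)cc3)=C\CC/C(CO[Si](c3ccccc3)(c3ccccc3)C(C)(C)C)=C/C[C@H]12 | intermediate (not isolated)
32 | methiodide of 31 | C[N+](C)(C)CC1C(=O)O[C@H]2C/C(COCc3ccc(OC)cc3)=C\CC/C(CO[Si](c3ccccc3)(c3ccccc3)C(C)(C)C)=C/C[C@H]12.[I-] | intermediate (not isolated)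
33 | (7R,8S)-15-[(tert-butyldiphenylsilyl)oxy]-14-[(4-methoxybenzyl)oxy]germacra-1(10),4,11(13)-trien-12,8-olide | C=C1C(=O)O[C@H]2C/C(COCc3ccc(OC)cc3)=C\CC/C(CO[Si](c3ccccc3)(c3ccccc3)C(C)(C)C)=C/C[C@H]12 | intermediate
34 | (7R,8S)-15-hydroxy-14-[(4-methoxybenzyl)oxy]germacra-1(10),4,11(13)-trien-12,8-olide | C=C1C(=O)O[C@H]2C/C(COCc3ccc(OC)cc3)=C\CC/C(CO)=C/C[C@H]12 | intermediate
35 | 2-hydroxy-2-methylpropanoic acid | CC(C)(O)C(=O)O | starting material
36 | triethylsilyl 2-methyl-2-[(triethylsilyl)oxy]propanoate | CC[Si](CC)(CC)OC(C)(C)C(=O)O[Si](CC)(CC)CC | intermediate (not isolated)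
37 | 2-methyl-2-[(triethylsilyl)oxy]propanoic acid | CC[Si](CC)(CC)OC(C)(C)C(=O)O | intermediate
38 | (7R,8S)-14-[(4-methoxybenzyl)oxy]-15-({2-methyl-2-[(triethylsilyl)oxy]propanoyl}oxy)germacra-1(10),4,11(13)-trien-12,8-olide | C=C1C(=O)O[C@H]2C/C(COCc3ccc(OC)cc3)=C\CC/C(COC(=O)C(C)(C)O[Si](CC)(CC)CC)=C/C[C@H]12 | intermediate
39 | (7R,8S)-14-hydroxy-15-({2-methyl-2-[(triethylsilyl)oxy]propanoyl}oxy)germacra-1(10),4,11(13)-trien-12,8-olide | C=C1C(=O)O[C@H]2C/C(CO)=C\CC/C(COC(=O)C(C)(C)O[Si](CC)(CC)CC)=C/C[C@H]12 | intermediate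
40 | CNP0194188.1, (7R,8S)-14-hydroxy-15-[(2-hydroxy-2-methylpropanoyl)oxy]germacra-1(10),4,11(13)-trien-12,8-olide (C1=C10 ring-cis, C4=C5 ring-trans) | C=C1C(=O)O[C@H]2C/C(CO)=C\CC/C(COC(=O)C(C)(C)O)=C/C[C@H]12 | target

## Step count and risks

Total step count: 23 (21 in the main line plus the preparations of 16 and 37).
Longest linear sequence: 21 steps (steps 1–7, 9–19 and 21–23).

Steps most likely to fail:

1. Step 14 (fragmentation). The C5–O bond sits on a five-membered ring and cannot reach a full 180° to C4–C8, so fragmentation may be slow enough for E2 loss of the mesylate to compete. Once the ketone is formed, any surviving alkoxide or amide could epimerise C7 or move C1=C10 into conjugation. Fallback: the fragmentation is run without a strong base and with a far better leaving group. It sets out from diol 21 (bypassing 22): Tf2O and 2,6-di-tert-butyl-4-methylpyridine in CH2Cl2 at −78 °C should sulfonylate the secondary C5 hydroxyl selectively to give the C5 triflate F1. On warming to 0 °C this is expected to fragment in the same flask, with the hindered pyridine as the only base, returning to the route at ketone 24.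

2. Step 15 (C8 reduction). The flexible ten-membered ring has its own facial bias (attack from the ring periphery), which may oppose or dilute catalyst control and deliver the 8R epimer, leading to the cis-fused lactone. Fallback: the ring's bias is used instead of fought. It sets out from ketone 24: LiBH(s-Bu)3 in THF at −78 °C under pure substrate control should give the 8R alcohol F2. A Mitsunobu reaction (PPh3, diisopropyl azodicarboxylate, 4-nitrobenzoic acid, toluene, 0 °C) inverts C8 to the 8S 4-nitrobenzoate F3, and methanolysis (K2CO3, MeOH) returns to the route at alcohol 25.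

3. Step 5 (desymmetrisation). The catalyst fixes only the configuration of the carbinol carbon; which carbonyl is reduced depends on discrimination between two primary substituents at C4 (CH2OSi and butenyl). Weak discrimination would give the C4-epimeric hydroxy ketone alongside 8. Fallback: biocatalytic desymmetrisation before silylation. It sets out from hydroxymethyl dione 6: an NADPH-dependent ketoreductase chosen from a commercial panel for this isomer (glucose/glucose dehydrogenase recycling, pH 7 buffer, 30 °C) selects carbonyl and face through its binding pocket and should give (2S,3S)-2-(but-3-en-1-yl)-3-hydroxy-2-(hydroxymethyl)cyclopentan-1-one F4. Selective silylation of the primary hydroxyl (t-BuPh2SiCl, imidazole, CH2Cl2, 0 °C) returns to the route at 8.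

## Further compounds

F1 | step 14 | C5 triflate of diol 21 (C8–OH free) | FC(F)(F)S(=O)(=O)O[C@H]1C[C@H](CCO[Si](C)(C)C(C)(C)C)[C@@]2(O)C/C(COCc3ccc(OC)cc3)=C\CC[C@]12CO[Si](c3ccccc3)(c3ccccc3)C(C)(C)C
F2 | step 15 | (1R,3E,7Z,10R)-10-{2-[(tert-butyldimethylsilyl)oxy]ethyl}-7-{[(tert-butyldiphenylsilyl)oxy]methyl}-3-{[(4-methoxybenzyl)oxy]methyl}cyclodeca-3,7-dien-1-ol (C8 epimer of 25) | O[C@@H]1C/C(COCc2ccc(OC)cc2)=C\CC/C(CO[Si](c2ccccc2)(c2ccccc2)C(C)(C)C)=C/C[C@@H]1CCO[Si](C)(C)C(C)(C)C
F3 | step 15 | 4-nitrobenzoate of alcohol 25 (8S) | O=C(O[C@H]1C/C(COCc2ccc(OC)cc2)=C\CC/C(CO[Si](c2ccccc2)(c2ccccc2)C(C)(C)C)=C/C[C@@H]1CCO[Si](C)(C)C(C)(C)C)c1ccc([N+](=O)[O-])cc1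
F4 | step 5 | (2S,3S)-2-(but-3-en-1-yl)-3-hydroxy-2-(hydroxymethyl)cyclopentan-1-one | O[C@H]1CCC(=O)[C@@]1(CCC=C)CO
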